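**Retrosynthetic overview**
- The target is cut first at the C7–acyl bond (a C7 aryllithium, flanked by O1 and the C6 methoxy oxygen, plus the Weinreb amide of silyl-protected 4-hydroxycinnamic acid) and then at the two methyl groups of the CMe2OH side chain (MeMgBr on a C2 tert-butyl ester).
- The strategy rests on the dihydrofuran ring: C2 is the one carbon bonded to both O1 and C3, so the other four ring atoms O1–C7a–C3a–C3 map onto an ortho-quinone methide. The ring is cut at C2–C3 and O1–C2 into that methide and a one-carbon, ester-stabilised sulfonium ylide whose ester is the latent CMe2OH group.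
- The methide is released from a 2-(tosylmethyl)phenol made from 5-methoxyresorcinol (formylation between the two oxygens, monobenzylation to fix which oxygen becomes O1, reduction, sulfinate substitution). The ylide comes from C2-symmetric trans-2,5-dimethylthiolane and tert-butyl bromoacetate.
- Ring order: the benzene ring is bought; the dihydrofuran ring is the only ring formed, in the [4+1] annulation that also sets C2; the chalcone arm is attached afterwards.

Key step: step 10

In step 10 whichever thiolanium enantiomer delivers (S) at C2 is taken; the same sequence supplies either enantiomer of the sulfide from the corresponding enantiopure hexane-2,5-diol.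

**Route**

Step 1
Reactants: 1 5-methoxyresorcinol
Product: 2 1-methoxy-3,5-bis(methoxymethoxy)benzene
Conditions: NaH (2.4 equiv), MOMCl (2.4 equiv), DMF, 0 °C to rt
Reagents that add atoms: chloromethyl methyl ether, COCCl
Why: Williamson-type O-alkylation of both phenoxides gives the bis-acetal, which installs two strongly chelating ortho-directing groups for step 2.

Step 2
Reactants: 2 1-methoxy-3,5-bis(methoxymethoxy)benzene
Product: 4 4-methoxy-2,6-bis(methoxymethoxy)benzaldehyde, via aryllithium 3 (not isolated)
Conditions: n-BuLi (1.2 equiv), THF, 0 °C; DMF, 0 °C to rt; H2O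
Reagents that add atoms: N,N-dimethylformamide, CN(C)C=O
Why: Directed ortho-metalation takes place at the carbon flanked by the two MOM ethers, which outcompete the single methoxy group as directors, and the aryllithium is formylated by DMF.

Step 3
Reactants: 4 4-methoxy-2,6-bis(methoxymethoxy)benzaldehyde
Product: 5 2,6-dihydroxy-4-methoxybenzaldehyde
Conditions: HCl (3 M aq), MeOH, 50 °C
Reagents that add atoms: none
Why: Acid-catalysed acetal exchange with methanol removes both MOM groups while the aryl methyl ether and the aldehyde are untouched.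

Step 4
Reactants: 5 2,6-dihydroxy-4-methoxybenzaldehyde
Product: 6 2-(benzyloxy)-6-hydroxy-4-methoxybenzaldehyde
Conditions: BnBr (1.05 equiv), K2CO3 (1.1 equiv), DMF, rt
Reagents that add atoms: benzyl bromide, BrCc1ccccc1
Why: Williamson etherification should stop after one alkylation because the remaining hydroxyl is held in a hydrogen bond to the aldehyde, and the symmetry of 5 makes the two hydroxyls equivalent, so this step alone decides which oxygen later becomes O1.

Step 5
Reactants: 6 2-(benzyloxy)-6-hydroxy-4-methoxybenzaldehyde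
Product: 7 3-(benzyloxy)-2-(hydroxymethyl)-5-methoxyphenol
Conditions: NaBH4 (1.5 equiv), THF/MeOH, 0 °C; neutral work-up, used directly
Reagents that add atoms: none
Why: Borohydride reduction of the aldehyde is chemoselective, and the easily ionised salicyl alcohol is kept cold and neutral and taken on at once.

Step 6
Reactants: 7 3-(benzyloxy)-2-(hydroxymethyl)-5-methoxyphenol
Product: 8 3-(benzyloxy)-5-methoxy-2-(tosylmethyl)phenol
Conditions: p-TolSO2H (1.5 equiv), CH2Cl2, rt
Reagents that add atoms: 4-methylbenzenesulfinic acid, Cc1ccc(cc1)S(=O)O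
Why: The electron-rich ortho-hydroxybenzyl alcohol ionises under the mild acidity of the sulfinic acid and the benzylic cation is captured at sulfur by sulfinate (SN1-type substitution), which gives the bench-stable sulfone.

Step 7
Reactants: 9 hexane-2,5-diol (C2-symmetric, enantiopure)
Product: 10 hexane-2,5-diyl dimethanesulfonate (C2-symmetric)
Conditions: MsCl (2.4 equiv), Et3N (3 equiv), CH2Cl2, −10 to 0 °C
Reagents that add atoms: methanesulfonyl chloride, CS(=O)(=O)Cl
Why: Sulfonylation occurs at oxygen, so both stereocentres are retained.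

Step 8
Reactants: 10 hexane-2,5-diyl dimethanesulfonate (C2-symmetric)
Product: 11 trans-2,5-dimethylthiolane
Conditions: Na2S·9H2O (1.2 equiv), EtOH, rt; distillation
Reagents that add atoms: sodium sulfide, [Na+].[Na+].[S-2]
Why: Two SN2 displacements by sulfur (intermolecular, then 5-exo-tet) invert both centres and give the trans, C2-symmetric thiolane.

Step 9
Reactants: 11 trans-2,5-dimethylthiolane; 12 tert-butyl bromoacetate
Product: 13 trans-1-(2-tert-butoxy-2-oxoethyl)-2,5-dimethylthiolan-1-ium bromide
Conditions: acetone (concentrated), rt, 48 h; trituration with Et2O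
Reagents that add atoms: none
Why: SN2 S-alkylation by the activated α-bromo ester gives a single sulfonium salt because the two lone pairs on sulfur of the C2-symmetric thiolane are homotopic, so sulfur is not a stereocentre.

Step 10
Reactants: 8 3-(benzyloxy)-5-methoxy-2-(tosylmethyl)phenol; 13 trans-1-(2-tert-butoxy-2-oxoethyl)-2,5-dimethylthiolan-1-ium bromide
Product: 17 tert-butyl (2S)-4-(benzyloxy)-6-methoxy-2,3-dihydro-1-benzofuran-2-carboxylate, via ortho-quinone methide 14 (not isolated), via sulfonium ylide 15 (not isolated), via betaine 16 (not isolated)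
Conditions: 13 (1.5 equiv, using the enantiomer that gives (S)-17), Cs2CO3 (3 equiv), CH2Cl2, −20 to 0 °C
Reagents that add atoms: none
Why: Proposed new method: Cs2CO3 deprotonates phenol 8, which expels sulfinate to give ortho-quinone methide 14 (stabilised by the para methoxy and ortho benzyloxy groups), and also converts salt 13 into ylide 15; the ylide carbon adds to the exocyclic CH2 of 14 (C2–C3 bond, ring rearomatised) to give betaine 16, whose phenoxide then displaces the thiolane (O1–C2 bond). The closest known reaction type is the [4+1] annulation of ortho-quinone methides released from 2-(sulfonylalkyl)phenols with ester-stabilised sulfonium ylides, whose asymmetric variants rely on a substituent at C3, whereas here the methide carbon is unsubstituted and the chiral sulfonium group alone must set C2. The dihydrofuran ring closes in a 5-exo-tet mode with inversion at C2. C2 is controlled by the C2-symmetric thiolanium group: a single ylide forms whose two faces are distinguished by the flanking ring methyl groups, and because the α-hydrogen of 16 is acidic the betaine epimers can interconvert, so with the chosen enantiomer of 13 the faster invertive closure of the (R)-betaine is expected to give (S)-17. The step needs enantioselectivity at C2, capture of 14 by the ylide ahead of self-condensation of 14, and no epimerisation of 17; these are served by the reagent-bound chiral group, by slow release of 14 in the presence of excess ylide, and by the mild carbonate base with the bulky tert-butyl ester, while the benzyl ether leaves only one phenol oxygen able to enter the ring.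

Step 11
Reactants: 17 tert-butyl (2S)-4-(benzyloxy)-6-methoxy-2,3-dihydro-1-benzofuran-2-carboxylate
Product: 18 2-[(2S)-4-(benzyloxy)-6-methoxy-2,3-dihydro-1-benzofuran-2-yl]propan-2-ol
Conditions: MeMgBr (4 equiv), THF, 0 °C to rt; H2O
Reagents that add atoms: methylmagnesium bromide, C[Mg]Br
Why: Double Grignard addition converts the ester into the tertiary alcohol, and carbonyl attack on the α-alkoxy ester should outpace enolisation, so C2 keeps its configuration.

Step 12
Reactants: 18 2-[(2S)-4-(benzyloxy)-6-methoxy-2,3-dihydro-1-benzofuran-2-yl]propan-2-ol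
Product: 19 (2S)-2-(2-hydroxypropan-2-yl)-6-methoxy-2,3-dihydro-1-benzofuran-4-ol
Conditions: H2 (1 atm), 10% Pd/C, EtOAc/MeOH, rt
Reagents that add atoms: none
Why: Catalytic hydrogenolysis cleaves only the benzyl ether, since the ring C2–O1 bond is not benzylic.

Step 13
Reactants: 19 (2S)-2-(2-hydroxypropan-2-yl)-6-methoxy-2,3-dihydro-1-benzofuran-4-ol
Product: 20 2-[(2S)-6-methoxy-4-(triisopropylsilyloxy)-2,3-dihydro-1-benzofuran-2-yl]propan-2-ol
Conditions: TIPSCl (1.2 equiv), imidazole (2.5 equiv), DMF, rt
Reagents that add atoms: chlorotriisopropylsilane, CC(C)[Si](Cl)(C(C)C)C(C)C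
Why: Silylation is selective for the phenol over the hindered tertiary alcohol, and the bulky silyl ether, a poor director, will shield C5 in the metalation of step 16.

Step 14
Reactants: 21 (E)-4-hydroxycinnamic acid
Product: 23 (E)-3-(4-hydroxyphenyl)-N-methoxy-N-methylprop-2-enamide, via O-acylisourea 22 (not isolated)
Conditions: MeNHOMe·HCl (1.2 equiv), EDC·HCl (1.2 equiv), N-methylmorpholine (2.5 equiv), CH2Cl2/DMF, 0 °C to rt
Reagents that add atoms: N,O-dimethylhydroxylamine hydrochloride, CNOC.Cl
Why: Carbodiimide-mediated amide coupling is selective for the amine over the phenol and leaves the (E)-alkene unchanged.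

Step 15
Reactants: 23 (E)-3-(4-hydroxyphenyl)-N-methoxy-N-methylprop-2-enamide
Product: 24 (E)-N-methoxy-N-methyl-3-[4-(triisopropylsilyloxy)phenyl]prop-2-enamide
Conditions: TIPSCl (1.2 equiv), imidazole (2.5 equiv), DMF, rt
Reagents that add atoms: chlorotriisopropylsilane, CC(C)[Si](Cl)(C(C)C)C(C)C
Why: Silylation masks the acidic phenol so that it cannot quench the aryllithium of step 16.

Step 16
Reactants: 20 2-[(2S)-6-methoxy-4-(triisopropylsilyloxy)-2,3-dihydro-1-benzofuran-2-yl]propan-2-ol; 24 (E)-N-methoxy-N-methyl-3-[4-(triisopropylsilyloxy)phenyl]prop-2-enamide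
Product: 26 (E)-1-[(2S)-2-(2-hydroxypropan-2-yl)-6-methoxy-4-(triisopropylsilyloxy)-2,3-dihydro-1-benzofuran-7-yl]-3-[4-(triisopropylsilyloxy)phenyl]prop-2-en-1-one, via C7-lithiated lithium alkoxide 25 (not isolated)
Conditions: n-BuLi (2.3 equiv), TMEDA, THF, 0 °C; 24 (1.3 equiv), −78 to 0 °C; AcOH then H2O
Reagents that add atoms: none
Why: The first equivalent of n-BuLi forms the lithium alkoxide and the second effects directed ortho-metalation at C7, the only position flanked by two ether oxygens (O1 and the C6 methoxy) while C5 is shielded by the TIPS ether, and the aryllithium adds to the amide carbonyl to give a chelated tetrahedral adduct that releases the enone only on work-up (Weinreb ketone synthesis).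

Step 17
Reactants: 26 (E)-1-[(2S)-2-(2-hydroxypropan-2-yl)-6-methoxy-4-(triisopropylsilyloxy)-2,3-dihydro-1-benzofuran-7-yl]-3-[4-(triisopropylsilyloxy)phenyl]prop-2-en-1-one
Product: 27 (E)-1-[(2S)-4-hydroxy-2-(2-hydroxypropan-2-yl)-6-methoxy-2,3-dihydro-1-benzofuran-7-yl]-3-(4-hydroxyphenyl)prop-2-en-1-one
Conditions: TBAF (2.5 equiv), AcOH (2.5 equiv), THF, 0 °C, exclusion of light
Reagents that add atoms: none
Why: Fluoride cleaves both aryl silyl ethers under buffered conditions that spare the chalcone, and the tertiary alcohol and C2 are not involved.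

**Compound list**
1 | 5-methoxyresorcinol | COc1cc(O)cc(O)c1 | starting material
2 | 1-methoxy-3,5-bis(methoxymethoxy)benzene | COCOc1cc(OC)cc(OCOC)c1 | intermediate
3 | 4-methoxy-2,6-bis(methoxymethoxy)phenyllithium | [Li]c1c(OCOC)cc(OC)cc1OCOC | intermediate
4 | 4-methoxy-2,6-bis(methoxymethoxy)benzaldehyde | COCOc1cc(OC)cc(OCOC)c1C=O | intermediate
5 | 2,6-dihydroxy-4-methoxybenzaldehyde | COc1cc(O)c(C=O)c(O)c1 | intermediate
6 | 2-(benzyloxy)-6-hydroxy-4-methoxybenzaldehyde | COc1cc(O)c(C=O)c(OCc2ccccc2)c1 | intermediate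
7 | 3-(benzyloxy)-2-(hydroxymethyl)-5-methoxyphenol | COc1cc(O)c(CO)c(OCc2ccccc2)c1 | intermediate
8 | 3-(benzyloxy)-5-methoxy-2-(tosylmethyl)phenol | Cc1ccc(cc1)S(=O)(=O)Cc1c(O)cc(OC)cc1OCc1ccccc1 | intermediate
9 | hexane-2,5-diol (C2-symmetric, enantiopure; stereochemistry of the diol-derived centres not shown in 9–11, 13, 15 and 16) | CC(O)CCC(C)O | starting material
10 | hexane-2,5-diyl dimethanesulfonate (C2-symmetric) | CC(OS(C)(=O)=O)CCC(C)OS(C)(=O)=O | intermediate
11 | trans-2,5-dimethylthiolane | CC1CCC(C)S1 | intermediate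
12 | tert-butyl bromoacetate | CC(C)(C)OC(=O)CBr | starting material
13 | trans-1-(2-tert-butoxy-2-oxoethyl)-2,5-dimethylthiolan-1-ium bromide | CC1CCC(C)[S+]1CC(=O)OC(C)(C)C.[Br-] | intermediate
14 | 5-(benzyloxy)-3-methoxy-6-methylidenecyclohexa-2,4-dien-1-one (ortho-quinone methide) | C=C1C(=O)C=C(OC)C=C1OCc1ccccc1 | intermediate
15 | 2-tert-butoxy-1-(trans-2,5-dimethylthiolan-1-ium-1-yl)-2-oxoethan-1-ide (sulfonium ylide) | CC1CCC(C)[S+]1[CH-]C(=O)OC(C)(C)C | intermediate
16 | 3-(benzyloxy)-2-[(2R)-3-tert-butoxy-2-(trans-2,5-dimethylthiolan-1-ium-1-yl)-3-oxopropyl]-5-methoxyphenolate (betaine) | CC1CCC(C)[S+]1[C@@H](C(=O)OC(C)(C)C)Cc1c([O-])cc(OC)cc1OCc1ccccc1 | intermediate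
17 | tert-butyl (2S)-4-(benzyloxy)-6-methoxy-2,3-dihydro-1-benzofuran-2-carboxylate | COc1cc(OCc3ccccc3)c2c(c1)O[C@H](C(=O)OC(C)(C)C)C2 | intermediate
18 | 2-[(2S)-4-(benzyloxy)-6-methoxy-2,3-dihydro-1-benzofuran-2-yl]propan-2-ol | COc1cc(OCc3ccccc3)c2c(c1)O[C@H](C(C)(C)O)C2 | intermediate
19 | (2S)-2-(2-hydroxypropan-2-yl)-6-methoxy-2,3-dihydro-1-benzofuran-4-ol | COc1cc(O)c2c(c1)O[C@H](C(C)(C)O)C2 | intermediate
20 | 2-[(2S)-6-methoxy-4-(triisopropylsilyloxy)-2,3-dihydro-1-benzofuran-2-yl]propan-2-ol | COc1cc(O[Si](C(C)C)(C(C)C)C(C)C)c2c(c1)O[C@H](C(C)(C)O)C2 | intermediate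
21 | (E)-4-hydroxycinnamic acid | OC(=O)/C=C/c1ccc(O)cc1 | starting material
22 | N-[3-(dimethylamino)propyl]-N'-ethyl-O-[(E)-3-(4-hydroxyphenyl)prop-2-enoyl]isourea | CCN=C(NCCCN(C)C)OC(=O)/C=C/c1ccc(O)cc1 | intermediate
23 | (E)-3-(4-hydroxyphenyl)-N-methoxy-N-methylprop-2-enamide | CON(C)C(=O)/C=C/c1ccc(O)cc1 | intermediate
24 | (E)-N-methoxy-N-methyl-3-[4-(triisopropylsilyloxy)phenyl]prop-2-enamide | CON(C)C(=O)/C=C/c1ccc(O[Si](C(C)C)(C(C)C)C(C)C)cc1 | intermediate
25 | lithium 2-[(2S)-7-lithio-6-methoxy-4-(triisopropylsilyloxy)-2,3-dihydro-1-benzofuran-2-yl]propan-2-olate | COc1cc(O[Si](C(C)C)(C(C)C)C(C)C)c2c(c1[Li])O[C@H](C(C)(C)O[Li])C2 | intermediate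
26 | (E)-1-[(2S)-2-(2-hydroxypropan-2-yl)-6-methoxy-4-(triisopropylsilyloxy)-2,3-dihydro-1-benzofuran-7-yl]-3-[4-(triisopropylsilyloxy)phenyl]prop-2-en-1-one | COc1cc(O[Si](C(C)C)(C(C)C)C(C)C)c2c(c1C(=O)/C=C/c1ccc(O[Si](C(C)C)(C(C)C)C(C)C)cc1)O[C@H](C(C)(C)O)C2 | intermediate
27 | (E)-1-[(2S)-4-hydroxy-2-(2-hydroxypropan-2-yl)-6-methoxy-2,3-dihydro-1-benzofuran-7-yl]-3-(4-hydroxyphenyl)prop-2-en-1-one | COc1cc(O)c2c(c1C(=O)/C=C/c1ccc(O)cc1)O[C@H](C(C)(C)O)C2 | target

**Step count**
Total step count: 17.
Longest linear sequence: 12 steps (steps 1–6, 10–13, 16, 17).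

**Steps most likely to fail**

1. Step 10. The unsubstituted quinone methide may self-condense faster than the ylide captures it, or the thiolanium group may discriminate the ylide faces poorly, so that C2 forms with low enantioselectivity. The fallback uses known chemistry, sets out from sulfone 8 and returns at alcohol 18, so step 11 is not needed. Excess 2-methylprop-1-enylmagnesium bromide in THF (−78 to 0 °C) deprotonates 8, triggers loss of sulfinate and adds 1,4 to the quinone methide to give 3-(benzyloxy)-5-methoxy-2-(3-methylbut-2-en-1-yl)phenol F1. TBSCl and imidazole in DMF convert it into tert-butyl[3-(benzyloxy)-5-methoxy-2-(3-methylbut-2-en-1-yl)phenoxy]dimethylsilane F2. Shi epoxidation of the trisubstituted alkene with the D-fructose-derived ketone (1,2:4,5-di-O-isopropylidene-β-D-erythro-2,3-hexodiulo-2,6-pyranose), Oxone (2KHSO5·KHSO4·K2SO4) and K2CO3 buffer in MeCN/dimethoxymethane/H2O at 0 °C should give tert-butyl{3-(benzyloxy)-2-{[(2R)-3,3-dimethyloxiran-2-yl]methyl}-5-methoxyphenoxy}dimethylsilane F3. TBAF in THF then frees the phenoxide, which opens the epoxide at its secondary carbon (5-exo-tet, inversion) to give (S)-configured 18.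

2. Step 16. The hindered, doubly ortho-substituted aryllithium may add slowly, or in conjugate fashion, to the unsaturated amide, so that the acyl transfer stalls or gives the wrong connectivity. The fallback sets out from 24 and 20 and returns at 26. DIBAL-H in THF at −78 °C reduces Weinreb amide 24 to (E)-3-[4-(triisopropylsilyloxy)phenyl]prop-2-enal F4. Aryllithium 25, generated from 20 as in step 16, adds 1,2 to this more electrophilic aldehyde to give (E)-1-[(2S)-2-(2-hydroxypropan-2-yl)-6-methoxy-4-(triisopropylsilyloxy)-2,3-dihydro-1-benzofuran-7-yl]-3-[4-(triisopropylsilyloxy)phenyl]prop-2-en-1-ol F5, as a mixture of carbinol epimers that is of no consequence. MnO2 in CH2Cl2 oxidises the allylic, benzylic alcohol selectively to enone 26.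

3. Step 6. Acid-promoted ionisation of the salicyl alcohol may lead to Friedel–Crafts self-alkylation of the very electron-rich ring (oligomerisation) in competition with sulfinate capture. The fallback sets out from aldehyde 6 and returns at sulfone 8, avoiding both the free benzylic alcohol and acid. Reductive amination of 6 with Me2NH and NaBH(OAc)3 in 1,2-dichloroethane gives the phenolic Mannich base 3-(benzyloxy)-2-[(dimethylamino)methyl]-5-methoxyphenol F6. Heating F6 with sodium 4-methylbenzenesulfinate and AcOH (1 equiv) in DMF at 90 °C exchanges dimethylamine for sulfinate by elimination–addition through the quinone methide under near-neutral conditions and gives 8.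

**Further compounds**
F1 | step 10 | 3-(benzyloxy)-5-methoxy-2-(3-methylbut-2-en-1-yl)phenol | COc1cc(O)c(CC=C(C)C)c(OCc2ccccc2)c1
F2 | step 10 | tert-butyl[3-(benzyloxy)-5-methoxy-2-(3-methylbut-2-en-1-yl)phenoxy]dimethylsilane | COc1cc(O[Si](C)(C)C(C)(C)C)c(CC=C(C)C)c(OCc2ccccc2)c1
F3 | step 10 | tert-butyl{3-(benzyloxy)-2-{[(2R)-3,3-dimethyloxiran-2-yl]methyl}-5-methoxyphenoxy}dimethylsilane | COc1cc(O[Si](C)(C)C(C)(C)C)c(C[C@H]2OC2(C)C)c(OCc2ccccc2)c1
F4 | step 16 | (E)-3-[4-(triisopropylsilyloxy)phenyl]prop-2-enal | O=C/C=C/c1ccc(O[Si](C(C)C)(C(C)C)C(C)C)cc1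
F5 | step 16 | (E)-1-[(2S)-2-(2-hydroxypropan-2-yl)-6-methoxy-4-(triisopropylsilyloxy)-2,3-dihydro-1-benzofuran-7-yl]-3-[4-(triisopropylsilyloxy)phenyl]prop-2-en-1-ol | COc1cc(O[Si](C(C)C)(C(C)C)C(C)C)c2c(c1C(O)/C=C/c1ccc(O[Si](C(C)C)(C(C)C)C(C)C)cc1)O[C@H](C(C)(C)O)C2
F6 | step 6 | 3-(benzyloxy)-2-[(dimethylamino)methyl]-5-methoxyphenol | CN(C)Cc1c(O)cc(OC)cc1OCc1ccccc1
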